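Its constants are invented; the result is computed.

Choose the feed.

common to all: second substrate 20.0 mM; catalyst 24 µM; time 100 min

| flask | starting material | reagent | remark |
|---|---|---|---|
| north-west | 20 mM | 50.0 mM (in portions, 3, over 80 min) | first portion at the start, last at 80 min |
| south | 20 mM | 50.0 mM | everything together at the start |
| south-west | 20 mM | 50.0 mM (fed, over 80 min) | all else is in the flask from the start; the feed brings no volume worth counting |
| east | 20 mM (fed, over 80 min) | 50.0 mM | all else is in the flask from the start; the feed brings no volume worth counting |

    starting material + reagent + catalyst → catalyst + target (k1 = 7.53 × 10⁵ /M²/h)
    second substrate + reagent + catalyst → catalyst + second product (k2 = 3.97 × 10⁵ /M²/h)
    starting material + target → side product (k3 = 22.9 /M/h)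
    target + catalyst ⇌ isomer of the product + catalyst, rate k4*[catalyst]*[target] forward; the back reaction follows from the equilibrium constant (K4 = 10.4, k4 = 3770 /M/h)

- percent here means starting material units held: one side product counts as two
- run time (north-west): 100 min

1. the flask that comes out highest in share of target in target plus side product, or "all alike" when all lie within 1.5 percentage points (north-west / south / south-west / east / all alike)
2. share of target in target plus side product at the end, north-west
3. share of target in target plus side product at the end, south
4. share of target in target plus side product at the end, south-west
5. share of target in target plus side product at the end, east

Starting material leaves by two routes, the main step with reagent and catalyst and the side step with target. Its concentration stands in both rates, so it cancels from their ratio. What remains is the branch ratio: reagent concentration over target concentration, times 0.789, the branch number, which is the main rate constant times the catalyst over the side rate constant. The branch number, a fixed ratio of rate constants at this catalyst charge, is the selectivity factor, while the branch ratio moves with the run. Each side event takes one starting material and one target and leaves two units of side product, so the share of target in newly converted material is the ratio minus one, over the ratio plus one.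

At the start there is no target, so that share is one whole. For the other end I take south. Second-order kinetics with both partners running down gives a conversion of 71.0 %. If the second substrate keeps taking reagent in its starting proportion, with the main step using 1.9 parts to its one, reagent falls to 28.3 mM. The branch number times the mean reagent is then 30.9 mM. Joining the two ends by a straight line, and leaving the isomer out, I get 74.5 % for south. I expect both feeds to end less far converted, which raises this share. Feeding reagent thins the top of the ratio, while feeding starting material leaves it whole, so I would charge east.

The forecast also names east, with 63 % for north-west, 64 % for south, 63 % for south-west and 75 % for east, on the ground that “feeding the starting material keeps its level low while target builds up”. Its south figure stands 10 percentage points under mine, and my ratio holds no starting material.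

The flasks give 66.5 % for north-west, 66.5 % for south, 69.8 % for south-west and 74.2 % for east, the highest, so south lies 8 points below my figure and south-west 6.8 points above the forecast. At 100 min the branch number and the amounts in the flask give a ratio of 2.46 in south. East at that time has a higher ratio than south, 3.36. Counting these two steps, newly converted material then becomes target at 42.2 % in south against 54.1 % in east.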